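**Retrosynthetic overview**

- Locants: ring C1 (C=O), C2 (propenyl), C3 (=CH), C4 (quaternary; OMe and styryl), C5 (C–OMe), C6 (=CH). The side-chain alkene is C7(Me)=C8H–Ar.
- The only ring made is the cyclohexa-2,5-dienone. It is closed last, C3–C4, from the acyclic enaminone 16. The enabling feature is the C1 carbonyl, cross-conjugated to both ring alkenes: C3 is its β-carbon (electrophilic once it bears a leaving group), and C4 is its γ-carbon through the C5(OMe)=C6 vinylogous ester (C–H acidic). C4 ends without hydrogen, so the dienone cannot aromatise.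
- The leaving group on C3 is 2-(methoxymethyl)pyrrolidine. It acts as a traceless controller of the C4 configuration and is expelled in the same operation.
- 16 comes from ynone 13 (MeOH adds at C5; the amine replaces OEt on C3). 13 comes from the acetylide of 5 and Weinreb amide 11 (C1–C6 bond).
- 5 comes from veratraldehyde, propanal and ethynylmagnesium bromide. 11 comes from 3-ethoxyacryloyl chloride and (E)-propenylboronic acid.

Key step: step 9

The sense of induction is to be established by experiment. Both enantiomers of the amine are equally available.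

**Step 1**
Reactants: 1 3,4-dimethoxybenzaldehyde; 2 propanal
Product: 3 (2E)-3-(3,4-dimethoxyphenyl)-2-methylprop-2-enal
Conditions: NaOH (cat.), EtOH–H2O, slow addition of 2, 0 °C to rt
Reagents that add atoms: none
Why: Crossed aldol condensation (Claisen–Schmidt type) of a non-enolisable aldehyde with propanal; E1cB dehydration should give the favoured (E)-enal, which fixes the C7=C8 geometry of the target.

**Step 2**
Reactants: 3 (2E)-3-(3,4-dimethoxyphenyl)-2-methylprop-2-enal
Product: 4 (1E)-1-(3,4-dimethoxyphenyl)-2-methylpent-1-en-4-yn-3-ol (racemic)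
Conditions: HC≡CMgBr (1.2 equiv), THF, 0 °C; then H2O
Reagents that add atoms: ethynylmagnesium bromide, C#C[Mg]Br
Why: 1,2-Addition of an alkynyl Grignard reagent to the enal; the carbinol centre is made racemic on purpose because it is planarised in step 9.

**Step 3**
Reactants: 4 (1E)-1-(3,4-dimethoxyphenyl)-2-methylpent-1-en-4-yn-3-ol
Product: 5 4-[(1E)-3-methoxy-2-methylpent-1-en-4-yn-1-yl]-1,2-dimethoxybenzene (racemic)
Conditions: NaH (1.05 equiv), MeI (1.2 equiv), THF, 0 °C to rt
Reagents that add atoms: iodomethane, CI
Why: Williamson etherification of the alkoxide, which one equivalent of NaH forms selectively over the less acidic alkyne C–H.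

**Step 4**
Reactants: 6 (2E)-3-ethoxyprop-2-enoyl chloride
Product: 7 (2E)-3-ethoxy-N-methoxy-N-methylprop-2-enamide
Conditions: MeNH(OMe)·HCl (1.05 equiv), pyridine (2.2 equiv), CH2Cl2, 0 °C
Reagents that add atoms: N,O-dimethylhydroxylamine hydrochloride, CNOC.Cl
Why: N-Acylation by the acid chloride (Weinreb amide formation), which is faster than vinylic substitution at the ethoxy-bearing carbon.

**Step 5**
Reactants: 7 (2E)-3-ethoxy-N-methoxy-N-methylprop-2-enamide
Product: 9 (2Z)-2-bromo-3-ethoxy-N-methoxy-N-methylprop-2-enamide, via dibromide 8 (not isolated)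
Conditions: Br2 (1.0 equiv), CH2Cl2, 0 °C; then Et3N (1.2 equiv), 0 °C to rt
Reagents that add atoms: bromine, BrBr
Why: Bromine addition to the enol-ether alkene followed by E1cB loss of HBr (α-H, β-Br), the standard route to (Z)-α-bromo-β-alkoxyacrylic derivatives with bromine cis to the alkoxy group.

**Step 6**
Reactants: 9 (2Z)-2-bromo-3-ethoxy-N-methoxy-N-methylprop-2-enamide; 10 (E)-prop-1-en-1-ylboronic acid
Product: 11 (2E,3E)-2-(ethoxymethylidene)-N-methoxy-N-methylpent-3-enamide
Conditions: Pd(PPh3)4 (5 mol %), K2CO3 (2 equiv), 1,4-dioxane–H2O, 80 °C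
Reagents that add atoms: none
Why: Suzuki–Miyaura coupling with retention at both alkenyl partners, which places the (E)-propenyl group cis to the ethoxy group.

**Step 7**
Reactants: 5 4-[(1E)-3-methoxy-2-methylpent-1-en-4-yn-1-yl]-1,2-dimethoxybenzene; 11 (2E,3E)-2-(ethoxymethylidene)-N-methoxy-N-methylpent-3-enamide
Product: 13 (2E,4E,9E)-10-(3,4-dimethoxyphenyl)-4-(ethoxymethylidene)-8-methoxy-9-methyldeca-2,9-dien-6-yn-5-one, via lithium acetylide 12 (not isolated)
Conditions: 5, n-BuLi (1.0 equiv), THF, −78 °C; then 11, −78 to −20 °C; then H2O (pH 7 buffer)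
Reagents that add atoms: none
Why: Weinreb ketone synthesis; the chelated tetrahedral adduct holds the acetylide addition at the ketone stage until work-up.

**Step 8**
Reactants: 13 (2E,4E,9E)-10-(3,4-dimethoxyphenyl)-4-(ethoxymethylidene)-8-methoxy-9-methyldeca-2,9-dien-6-yn-5-one; 14 2-(methoxymethyl)pyrrolidine, the enantiomer that gives (S)-20
Product: 16 (2E,4E,6E,9E)-10-(3,4-dimethoxyphenyl)-7,8-dimethoxy-4-{[2-(methoxymethyl)pyrrolidin-1-yl]methylidene}-9-methyldeca-2,6,9-trien-5-one (epimers at the methoxy-bearing sp3 carbon), via bis(vinylogous ester) 15 (not isolated)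
Conditions: MeOH (10 equiv), DABCO (10 mol %), CH2Cl2, 0 °C to rt; then 14 (1.1 equiv), rt
Reagents that add atoms: methanol, CO
Why: Amine-catalysed oxa-Michael addition of methanol to the ynone β-carbon places the C5 methoxy group, and the secondary amine then replaces ethoxide by addition–elimination only at the unhindered alkoxymethylene CH, which should give the (E)-enaminone.

**Step 9**
Reactants: 16 (2E,4E,6E,9E)-10-(3,4-dimethoxyphenyl)-7,8-dimethoxy-4-{[2-(methoxymethyl)pyrrolidin-1-yl]methylidene}-9-methyldeca-2,6,9-trien-5-one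
Product: 20 (4S)-4-[(1E)-1-(3,4-dimethoxyphenyl)prop-1-en-2-yl]-4,5-dimethoxy-2-[(1E)-prop-1-en-1-yl]cyclohexa-2,5-dien-1-one, via potassium trienolate 17 (not isolated), via potassium amino-enolate 18 (not isolated), via Mannich base 19 (not isolated)
Conditions: KHMDS (1.15 equiv), THF, −78 to 0 °C; then AcOH (3 equiv), 0 °C to rt
Reagents that add atoms: none
Why: Proposed new method: KHMDS removes the only acidic hydrogen, C4–H (γ to the C1 ketone through the C5=C6 vinylogous ester and doubly allylic); the U-shaped cross-conjugated trienolate 17 (C3=C2–C1(OK)=C6–C5=C4) closes C3–C4 to amino-enolate 18, acetic acid protonates it to Mannich base 19, and β-elimination of the amine gives 20, which cannot tautomerise to a phenol because C4 carries no hydrogen. The closest known reaction types are the facile electrocyclisation of 3-oxidohexatrienes, the electrocyclisation–amine elimination of 1-aminohexatrienes used in benzannulations, and addition–elimination on enamines that bear 2-(methoxymethyl)pyrrolidine as a chiral leaving group to build quaternary carbons on enolates; their union in a ring closure to a quinol ether is new. The six-membered ring closes in the thermally allowed disrotatory 6π mode, equivalent to a 6-endo-trig vinylogous Michael addition. The C4 configuration is controlled by the pyrrolidine stereocentre: allylic strain with the cis propenyl group turns the substituted pyrrolidine carbon toward C3–H at the mouth of the triene, its CH2OMe arm covers one face of C3, C4 bonds to the open face, and with methoxy inside and styryl outside on C4=C5 this disrotation should give (S) from the appropriate enantiomer of 14; potassium bridging of the arm oxygen and the inside C4 methoxy acts in the same sense, and the transient C3 stereocentre vanishes with the auxiliary. The step needs periselectivity over the 8π closure C3–C8 and a single C4=C5 geometry in the closing isomer; both rest on the size difference at C4, because the bulky trisubstituted styryl group avoids the inside position that the 8π path demands, and bonding at C8 would also cost the styrene conjugation.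

**Compound list**

1 | 3,4-dimethoxybenzaldehyde | COc1ccc(C=O)cc1OC | starting material
2 | propanal | CCC=O | starting material
3 | (2E)-3-(3,4-dimethoxyphenyl)-2-methylprop-2-enal | O=C/C(C)=C/c1ccc(OC)c(OC)c1 | intermediate
4 | (1E)-1-(3,4-dimethoxyphenyl)-2-methylpent-1-en-4-yn-3-ol, racemic | C#CC(O)/C(C)=C/c1ccc(OC)c(OC)c1 | intermediate
5 | 4-[(1E)-3-methoxy-2-methylpent-1-en-4-yn-1-yl]-1,2-dimethoxybenzene, racemic | C#CC(OC)/C(C)=C/c1ccc(OC)c(OC)c1 | intermediate
6 | (2E)-3-ethoxyprop-2-enoyl chloride | CCO/C=C/C(=O)Cl | starting material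
7 | (2E)-3-ethoxy-N-methoxy-N-methylprop-2-enamide | CCO/C=C/C(=O)N(C)OC | intermediate
8 | 2,3-dibromo-3-ethoxy-N-methoxy-N-methylpropanamide (not isolated) | CCOC(Br)C(Br)C(=O)N(C)OC | intermediate
9 | (2Z)-2-bromo-3-ethoxy-N-methoxy-N-methylprop-2-enamide | CCO/C=C(\Br)C(=O)N(C)OC | intermediate
10 | (E)-prop-1-en-1-ylboronic acid | C/C=C/B(O)O | starting material
11 | (2E,3E)-2-(ethoxymethylidene)-N-methoxy-N-methylpent-3-enamide | CCO/C=C(\C=C\C)C(=O)N(C)OC | intermediate
12 | lithium acetylide of 5 (not isolated) | [Li]C#CC(OC)/C(C)=C/c1ccc(OC)c(OC)c1 | intermediate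
13 | (2E,4E,9E)-10-(3,4-dimethoxyphenyl)-4-(ethoxymethylidene)-8-methoxy-9-methyldeca-2,9-dien-6-yn-5-one, racemic | CCO/C=C(\C=C\C)C(=O)C#CC(OC)/C(C)=C/c1ccc(OC)c(OC)c1 | intermediate
14 | 2-(methoxymethyl)pyrrolidine, one enantiomer (its configuration not encoded in any SMILES) | COCC1CCCN1 | starting material
15 | (2E,4E,6E,9E)-10-(3,4-dimethoxyphenyl)-4-(ethoxymethylidene)-7,8-dimethoxy-9-methyldeca-2,6,9-trien-5-one, racemic (not isolated) | CCO/C=C(\C=C\C)C(=O)/C=C(/OC)C(OC)/C(C)=C/c1ccc(OC)c(OC)c1 | intermediate
16 | (2E,4E,6E,9E)-10-(3,4-dimethoxyphenyl)-7,8-dimethoxy-4-{[2-(methoxymethyl)pyrrolidin-1-yl]methylidene}-9-methyldeca-2,6,9-trien-5-one, epimers at the methoxy-bearing sp3 carbon | COCC1CCCN1/C=C(\C=C\C)C(=O)/C=C(/OC)C(OC)/C(C)=C/c1ccc(OC)c(OC)c1 | intermediate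
17 | potassium trienolate of 16; C2 cis to C5 on C1=C6, C4 methoxy cis to C6 on C4=C5 (not isolated) | [K+].COCC1CCCN1/C=C(\C=C\C)/C([O-])=C\C(OC)=C(OC)\C(C)=C\c1ccc(OC)c(OC)c1 | intermediate
18 | cyclised potassium amino-enolate; amine on C3 cis to the styryl group on C4, C4 arranged as in 20 (not isolated) | [K+].C/C=C/C1=C([O-])C=C(OC)[C@@](OC)(/C(C)=C/c2ccc(OC)c(OC)c2)[C@H]1N3CCCC3COC | intermediate
19 | Mannich base, the C2-protonated ketone of 18, C2 configuration undefined (not isolated) | C/C=C/C1C(=O)C=C(OC)[C@@](OC)(/C(C)=C/c2ccc(OC)c(OC)c2)[C@H]1N3CCCC3COC | intermediate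
20 | (4S)-4-[(1E)-1-(3,4-dimethoxyphenyl)prop-1-en-2-yl]-4,5-dimethoxy-2-[(1E)-prop-1-en-1-yl]cyclohexa-2,5-dien-1-one | C/C=C/C1=C[C@](OC)(/C(C)=C/c2ccc(OC)c(OC)c2)C(OC)=CC1=O | target

**Step count**

Total step count: 9.
Longest linear sequence: 6 steps (steps 1–3 or 4–6, then 7–9).

**Steps most likely to fail**

Step 9 (Proposed new method). In the electron-rich trienolate the amino group may twist out of conjugation, which loosens the conformational lock of the auxiliary. Closure through the minor C4=C5 isomer would also deliver the antipode. Both processes lower the enantiomeric purity.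

The fallback gives up induction and uses classical operations only. It sets out from 13. Methanol is added as in the first half of step 8 and 15 is isolated. Catalytic KOt-Bu in THF at 0 °C triggers the alkoxide-induced addition–elimination of the carbon acid on the alkoxymethylene ketone; ethoxide is the leaving group and carries the chain. This should give the racemic dienone F1. Preparative SFC on an immobilised polysaccharide phase then separates 20 from the (R)-dienone F2. The fallback comes back to the route at 20.

Step 8. The ynone may undergo propargyl–allenyl isomerisation under amine catalysis. The auxiliary amine may also attack residual ynone or C5 instead of C3.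

The fallback reverses the order of events and sets out from 11. Amine 14 replaces ethoxide first, giving the enamino Weinreb amide F3. Acetylide 12 is acylated by F3 to the amino-ynone F4, whose amine is not exchangeable. Methanol is then added with catalytic NaOMe in MeOH. The fallback comes back to the route at 16.

Step 7. The push–pull, α-branched Weinreb amide may be acylated slowly, and long contact would let the basic acetylide isomerise or degrade the ynone.

The fallback replaces acylation by carbonyl addition and oxidation, and sets out from 11. DIBAL-H at −78 °C gives the dienal F5. Acetylide 12 adds to it to give the propargylic alcohol F6. MnO2 in CH2Cl2 oxidises the doubly activated carbinol. The fallback comes back to the route at 13.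

**Further compounds**

F1 | step 9 | 4-[(1E)-1-(3,4-dimethoxyphenyl)prop-1-en-2-yl]-4,5-dimethoxy-2-[(1E)-prop-1-en-1-yl]cyclohexa-2,5-dien-1-one, racemic | C/C=C/C1=CC(OC)(/C(C)=C/c2ccc(OC)c(OC)c2)C(OC)=CC1=O
F2 | step 9 | (4R)-4-[(1E)-1-(3,4-dimethoxyphenyl)prop-1-en-2-yl]-4,5-dimethoxy-2-[(1E)-prop-1-en-1-yl]cyclohexa-2,5-dien-1-one | C/C=C/C1=C[C@@](OC)(/C(C)=C/c2ccc(OC)c(OC)c2)C(OC)=CC1=O
F3 | step 8 | (2E,3E)-N-methoxy-2-{[2-(methoxymethyl)pyrrolidin-1-yl]methylidene}-N-methylpent-3-enamide | COCC1CCCN1/C=C(\C=C\C)C(=O)N(C)OC
F4 | step 8 | (2E,4E,9E)-10-(3,4-dimethoxyphenyl)-8-methoxy-4-{[2-(methoxymethyl)pyrrolidin-1-yl]methylidene}-9-methyldeca-2,9-dien-6-yn-5-one, epimers at the methoxy-bearing sp3 carbon | COCC1CCCN1/C=C(\C=C\C)C(=O)C#CC(OC)/C(C)=C/c1ccc(OC)c(OC)c1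
F5 | step 7 | (2E,3E)-2-(ethoxymethylidene)pent-3-enal | CCO/C=C(\C=C\C)C=O
F6 | step 7 | (2E,4E,9E)-10-(3,4-dimethoxyphenyl)-4-(ethoxymethylidene)-8-methoxy-9-methyldeca-2,9-dien-6-yn-5-ol, mixture of diastereomers | CCO/C=C(\C=C\C)C(O)C#CC(OC)/C(C)=C/c1ccc(OC)c(OC)c1
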